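Left-handed product cannot pass 50.0% of the charged substrate while each hand stays itself, for the left-handed substrate is that share of the charge; this is the ceiling of a plain kinetic resolution. The meeting on the zeta flask began there.

| flask | left-handed substrate | right-handed substrate | reagent | temperature | remark | time |
|---|---|---|---|---|---|---|
| zeta | 0.25 M | 0.25 M | 2 equiv | 0 °C | the very flask that is asked about, followed so far |  |
| delta | 0.12 M | 0.12 M | 2 equiv | 6 °C | run made earlier |  |
| flask | 0.25 M | 0.25 M | 2.00 equiv | 0 °C |  | 8.0 h |

| run | time / h | left-handed product / % |
|---|---|---|
| zeta | 0.500 | 19.8 |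
| zeta | 0.833 | 26.7 |
| zeta | 1.33 | 32.5 |
| zeta | 2.00 | 37.7 |
| zeta | 3.00 | 41.4 |
| zeta | 4.00 | 43.7 |
| zeta | 6.00 | 47.1 |
| delta | 0.200 | 7.7 |
| delta | 0.667 | 19.8 |
| delta | 1.00 | 24.3 |
| delta | 1.50 | 29.8 |
| delta | 2.50 | 36.1 |
| delta | 3.00 | 38.7 |
| delta | 4.00 | 42.4 |

(each reading ± 0.3 percentage points)

- blue: change nothing and wait 2.5 h more
- red: at 8.0 h take out 90% of the left-handed product then present, then wait 2.5 h
- amber: at 8.0 h add reagent, 50.0% of the amount charged, then wait 2.5 h
- green: at 8.0 h raise the temperature by 20 K, then wait 2.5 h

- reagent is single-handed; left-handed substrate and right-handed substrate are mirror images of each other, charged as a racemate, each of them at the stated concentration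
- what is taken out of left-handed product is counted as made
- additions bring no volume worth counting
- the handed part of reagent does not stay in what it makes, so the products of the two hands are mirror images too

- left-handed product, in percent of the left-handed substrate and right-handed substrate together first charged, at 8.0 h
- which option adds most left-handed product ("none" when 2 percentage points or less is all one gets) (blue / red / amber / green / none)
- left-handed product present, with what was taken out counted in, in percent of the left-handed substrate and right-handed substrate together first charged, after red
- left-handed product present, with what was taken out counted in, in percent of the left-handed substrate and right-handed substrate together first charged, after green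

The forecaster held to the ceiling. He gave 48.3% at 8.0 h, 49.8% after red, 49.7% after green, and as best none: “So no option can add more than 2 points.”

The minute-taker objected, with a reckoning of her own. Between 4.00 h and 6.00 h the zeta flask gained 3.4 percentage points, more than the 2.9 points then left below the ceiling. So she took the whole 52.9% not yet left-handed product as one pool, drained at that late pace. This gave 21.6 h: the remainder half-life, the time in which what is not yet left-handed product halves at the late pace.

Then she counted. Up to 8.0 h lie 0.0926 half-lives, which gives 50.4%, not the forecast's figure. By the same count, blue adds 3.8 points.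

For heat she compared the runs. Zeta and delta read the same yield at 0.500 h and 0.667 h, at 0.25 M and 0.12 M, so concentration times time suggests a clock factor of 1.56 between 0 °C and 6 °C. Read as an Arrhenius slope, that factor gives an apparent barrier of 47.1 kJ mol⁻¹. On the assumption that the tail keeps it, a rise of 20 K from the flask's own 0 °C gives a clock factor of 4.12. Green's wait then counts 0.477 half-lives and adds 14 points. She named green; red and amber she did not reckon.

The flask gives 49.8% at 8.0 h, 52.8% after red and 70.1% after green, which adds 20 points, the most of the options. At 8.00 h the flask still holds 19.0% right-handed substrate and 16.5% achiral form. Counted from the true 49.8%, the same 0.477 half-lives give green 14 points: the right choice, and low.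

    reagent + left-handed substrate → left-handed product (k = 2.50 L mol⁻¹ h⁻¹, Ea = 56.0 kJ mol⁻¹)
    reagent + right-handed substrate → right-handed product (k = 0.200 L mol⁻¹ h⁻¹, Ea = 59.0 kJ mol⁻¹)
    left-handed substrate ⇌ achiral form (K = 1.30, k = 0.130 h⁻¹, Ea = 97.0 kJ mol⁻¹, ΔH = −14.0 kJ mol⁻¹)
    right-handed substrate ⇌ achiral form (K = 1.30, k = 0.130 h⁻¹, Ea = 97.0 kJ mol⁻¹, ΔH = −14.0 kJ mol⁻¹)
    reagent ⇌ dormant form (K = 0.140, k = 0.340 h⁻¹, Ea = 87.0 kJ mol⁻¹, ΔH = −32.0 kJ mol⁻¹)
    reagent → decomposition product (k = 5.00 × 10⁻⁴ h⁻¹, Ea = 110 kJ mol⁻¹)
    (constants at 0 °C)

For the repeat at 25 °C, the same barrier gives a clock factor of 5.69, so 1.83 half-lives lie beyond the last reading and the count gives 85.2%. That flask computes to 82.7%.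

The earlier runs and the new flask were computed from invented constants.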